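In a one-step world, substrate would pass straight into double product, and the two columns of a run would add up to the whole charge. I set the flasks and the runs beside that picture.

| flask | substrate | reagent | temperature | remark | time |
|---|---|---|---|---|---|
| red | 0.54 M | 1.2 M | 31 °C | run made earlier |  |
| green | 1.2 M | 1.2 M | 45 °C | run made earlier |  |
| violet | 0.80 M | 2.4 M | 31 °C | run made earlier |  |
| larch | 0.80 M | 1.20 M | 50 °C |  | 30 h |
| oak | 0.80 M | 1.20 M | 25 °C |  | 30 h |

- red (time / h: double product / %, substrate / %): 15.0: 34, 59; 30.0: 53, 35; 48.0: 68, 26; 60.0: 69, 25; 72.0: 76, 18
- green (time / h: double product / %, substrate / %): 2.50: 14, 69; 8.00: 36, 52; 15.0: 40, 45; 20.0: 40, 44; 30.0: 44, 48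
- violet (time / h: double product / %, substrate / %): 6.00: 27, 63; 12.0: 51, 38; 20.0: 63, 25; 40.0: 84, 11; 72.0: 94, 6

(each reading ± 2 percentage points)



1. the flask that comes out highest in amount of double product, in percent of the substrate charged, or "all alike" when all lie within 1.5 percentage points (larch / oak / all alike)
2. double product at the end, in percent of the substrate charged, larch
3. double product at the end, in percent of the substrate charged, oak

I read the green table downward. Its first row shows 69% substrate and 14% double product, so 17.0% stood in neither column, and I took that for a first product. Its last rows stall, with double product at 40% and then 44%, and substrate at 48%. Two reagent per double product explains this: shared out that way, the green charge gives a ceiling of 50.0%. That run ended 6 percentage points below it. For larch and oak, where reagent is the limiting reagent, the ceiling is 75.0%.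

The same first row gives an apparent loss of substrate of 0.148 h⁻¹ at 45 °C, an average over that stretch and not a true first-order constant, since the green run has no excess of reagent and its [reagent] falls. The first red row, at the same starting [reagent], gives 0.0352 h⁻¹ at 31 °C, so this apparent rate doubled every 6.74 K.

I carried one quantity: the exposure, this rate at the flask's temperature multiplied by its time. Integrated with this apparent rate held constant, a flask keeps exp(−exposure) of its substrate, and in that estimate the ceiling is met at an exposure of 1.39.

Larch has 7.45, past that mark, so I put it at the ceiling less the green shortfall, 69.0%. Oak has 0.569, short of it, so it keeps 56.6% substrate. The first violet row, with oak's substrate charge, has 10 points in neither column, which leaves oak 33.4%.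

The forecast named larch, with 68% and 29% (“Larch reaches the reagent limit”), so my oak stood higher than its figure.

The flasks gave larch as highest, with larch at 67.7% and oak at 31.6%.

    reagent + double product ⇌ triple product + by-product (K = 19.0, k = 5.30 × 10⁻⁴ L mol⁻¹ h⁻¹, Ea = 87.0 kJ mol⁻¹, ΔH = −12.0 kJ mol⁻¹)
    substrate + reagent → first product + by-product (k = 0.0220 L mol⁻¹ h⁻¹, Ea = 75.0 kJ mol⁻¹)
    reagent + first product → double product + by-product (k = 0.120 L mol⁻¹ h⁻¹, Ea = 68.0 kJ mol⁻¹)
    (constants at 25 °C)

Oak held 56.5% substrate at 30.0 h, an exposure of 0.571 against my 0.569. Two things together held it at 31.6%: the reading at 30 h rather than at 300 h, and the shrinking supply of reagent. Read at 300 h, oak stands at 69.0%, under the ceiling of 75.0%, and at 30 h with its reagent kept from shrinking it stands at 44.4%. A flask like oak kept at 40 °C has an exposure of 2.66, past the mark, and it holds 61.0% double product with 11.2% of its reagent left.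

All runs were computed with made-up constants, and the scatter is random.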